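(The runs are simulated for substances that don't exist.)

Slowness was what I looked for first in the earlier runs, since maple and alder had to be read from them.

| setting | ochre | violet | teal | maple | alder |
|---|---|---|---|---|---|
| left-handed substrate | 0.50 mM | 0.50 mM | 0.50 mM | 0.50 mM | 0.50 mM |
| right-handed substrate | 0.50 mM | 0.50 mM | 0.50 mM | 0.50 mM | 0.50 mM |
| partner | 2.2 equiv (fed, over 15 s) | 2.2 equiv (fed, over 15 s) | 2.2 equiv (fed, over 15 s) | 2.20 equiv (fed, over 15 s) | 2.20 equiv (fed, over 15 s) |
| free catalyst | 0.032 mol% | 0.04 mol% | 0.047 mol% | 0.05 mol% | 0.03 mol% |
| racemization catalyst | 0.1 mol% | 0.1 mol% | 0.1 mol% | 0.1 mol% | 0.1 mol% |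
| added ligand | 1.3 µM | 1.3 µM | 1.3 µM | 1.3 µM | 1.3 µM |
| remark | run made earlier | run made earlier | run made earlier |  |  |
| time |  |  |  | 2.5 min | 2.5 min |

| run | time / s | right-handed substrate / % | left-handed substrate / % |
|---|---|---|---|
| ochre | 10.0 | 47.2 | 41.7 |
| ochre | 15.0 | 42.5 | 34.3 |
| ochre | 30.0 | 35.3 | 25.0 |
| ochre | 60.0 | 29.7 | 22.4 |
| ochre | 120 | 24.6 | 23.1 |
| violet | 20.0 | 36.7 | 26.5 |
| violet | 40.0 | 30.2 | 20.9 |
| violet | 60.0 | 26.8 | 20.4 |
| violet | 80.0 | 25.0 | 20.0 |
| violet | 120 | 23.4 | 20.4 |
| teal | 10.0 | 45.4 | 39.5 |
| teal | 25.0 | 33.5 | 22.0 |
| teal | 50.0 | 25.6 | 18.0 |
| teal | 80.0 | 24.2 | 18.8 |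
| teal | 120 | 21.6 | 20.5 |

(standard deviation of a reading: 0.5 percentage points)

- free catalyst is single-handed; left-handed substrate and right-handed substrate are mirror images of each other, charged as a racemate, each of them at the stated concentration
- steps thought possible: partner + free catalyst + left-handed substrate -> free catalyst + left-handed product; partner + free catalyst + right-handed substrate -> free catalyst + right-handed product; left-handed substrate + racemization catalyst <-> right-handed substrate + racemization catalyst; partner <-> dormant form; partner -> decomposed reagent; racemization catalyst + added ligand <-> idle complex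
- an excess is the difference of the two amounts in percent of their sum
- an excess is below zero if the other one leads

- the winner by excess of right-handed substrate over left-handed substrate among what is left of the two; "neither" if no more than 2 percentage points parts them (maple / alder / neither)
- excess of right-handed substrate over left-handed substrate among what is left of the two at the end, maple
- excess of right-handed substrate over left-handed substrate among what is left of the two at the end, alder

First, had these flasks stopped? The ochre run consumed 48 percentage points of its substrate in the first 60.0 s but 4.4 points in the next 60.0 s, so it had nearly stalled. Why, when the partner charged was more than the two substrates together? I followed one partner molecule. Each product takes one, and by 120 s the ochre products accounted for 47.5% of the partner charged. In ochre a partner molecule had thus reached a substrate about half the time, and I took the partner for the limiting reagent.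

Second, what became of the excess in the stalled flask? At 60.0 s ochre read 14.0% and violet 13.6%, a mean of 13.8%. At 120 s their mean was 5.00%. These readings gave the fading half-life, the time in which a stalled flask with this racemization catalyst and added ligand loses half its excess: 41.0 s.

Third, what stood at 2.5 min? From 60.0 s that is 2.20 half-lives, leaving 3.01%. Ochre and violet, at different loadings, differed by 0.40 points at 60.0 s and by 3.7 points at 120 s, each excess a small difference of readings that scatter by 0.5 points. I took that gap for scatter, reckoned this figure for maple and alder alike and expected neither to win.

The forecast also said neither, with 2.2% for maple and 2.8% for alder, holding that “racemization simply erases the excess”. Unlike my single figure, it put alder slightly higher.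

The flasks gave neither: maple 3.23%, alder 2.55%. Maple led, but by 0.68 points, less than the margin of 2 points.

    partner + free catalyst + left-handed substrate → free catalyst + left-handed product (k = 4.20 × 10⁸ M⁻² s⁻¹)
    partner + free catalyst + right-handed substrate → free catalyst + right-handed product (k = 1.70 × 10⁸ M⁻² s⁻¹)
    left-handed substrate + racemization catalyst ⇌ right-handed substrate + racemization catalyst, rate k3*[racemization catalyst]*[left-handed substrate] forward; the back reaction follows from the equilibrium constant (k = 45000 M⁻¹ s⁻¹)
    partner ⇌ dormant form (K = 0.170, k = 0.00820 s⁻¹)
    partner → decomposed reagent (k = 0.0370 s⁻¹)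
    racemization catalyst + added ligand ⇌ idle complex, settled at all times (K = 1.10 × 10⁶ M⁻¹)

A neighbour flask was alder with 0.0033 mM of added ligand. At the end its racemization catalyst outside the idle complex stood at 23.7% of charge, against 46.8% in alder. Scaling by that ratio gave a fading half-life of 80.7 s, twice the value read from ochre and violet. Starting from the ochre and violet mean of 13.8% at 60.0 s, I reckoned 6.37% at 2.5 min. The neighbour flask gave more than that: an excess of 8.21%.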